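Target is paid for in partner, so the account to keep is what else draws on that partner, and what else reaches the starting material first.

| flask | starting material | partner | second substrate | time | remark |
|---|---|---|---|---|---|
| cedar | 2.0 mM | 1.10 equiv | 1.00 equiv (fed, over 40 s) | 1.0 min | all else is in the flask from the start; the feed brings no volume worth counting |
| oak | 2.0 mM | 1.10 equiv | 1.00 equiv | 1.0 min | everything together at the start |
| larch | 2.0 mM | 1.10 equiv (fed, over 40 s) | 1.00 equiv | 1.0 min | all else is in the flask from the start; the feed brings no volume worth counting |

- which flask leads in amount of target, in percent of the starting material charged ("all alike" within 1.5 percentage points) (cedar / oak / larch / all alike)
- how much target is there at the end, in percent of the starting material charged: cedar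
- how much target is there at the end, in percent of the starting material charged: oak
- how much target is there at the end, in percent of the starting material charged: larch

    second substrate + target ⇌ idle adduct, settled at all times (K1 = 1200 /M)
    second substrate + partner → second product (k2 = 448 /M/s)
    starting material + partner → target (k3 = 480 /M/s)
    partner → decomposed reagent (k4 = 0.0702 /s)
    2 second substrate → homo dimer (k5 = 19.9 /M/s)
    starting material + second substrate → cross product (k6 = 652 /M/s)

- target is meant together with its idle adduct
- a step written with two of one species runs at k times the square of its concentration and takes two of it each time
- run time (cedar): 1.0 min

For the cross step to keep pace with the productive step while partner stands at its full charge, free second substrate would have to stand at 0.810 of the starting-material charge. In cedar, the feed brings 0.0237 within the 0.947 s lifetime of starting material, far less. Cedar's loss therefore lies with the partner's decay, measured by the decay share, the fraction of the charge of starting material at which decay of partner keeps pace with its productive step, 0.0731.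

Let y be the fraction of starting material that the partner never reaches. Leaving second substrate out of the count, the partner's excess over the charge, 0.100, plus y equals the decay share times ln of the reciprocal of y. Two rounds of substitution give 0.0913 and 0.0751, with mean 0.0832, so cedar holds 91.7% target.

In oak, the ratio at the start gives a split of 44.7%. In larch, the cross step thins starting material to the decay share within 10.5 s, shorter than the feed, and the partner fed by then, shared with second substrate, leaves 14.9%. The reckoning leads with cedar.

The forecast names cedar, with 88% (84% to 92%) for cedar, 51% (46% to 56%) for oak and 17% (12% to 23%) for larch, holding that in cedar “the starting material meets the partner almost alone in the first few seconds”.

The simulation gives cedar: 87.5% in cedar, 51.3% in oak and 12.9% in larch.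

Cedar stands 4.2 percentage points below the reckoning, and its second product, 5.21% of the charge, is partner the balance left out. The neighbour of cedar with 0.440 equiv of partner, where partner is the limiting reagent, gives by the same decay share 0.398, then 0.403, and it stores 39.7%. With the cross step taken away, larch still trails cedar, but the difference between them falls from 75 points to 16 points.

The constants used here belong to no real substance; the result is computed.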